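Numbering (cembrane): C1 ring CH bearing C15; C3 lactone O–CH; C4 C(OH)CH3; C7 CHOH; C8 methylidene carbon; C11/C12 epoxide; C15 lactone CH(CH3); C16 lactone C=O; C17–C20 are the carbons on C15, C4, C8 and C12.
Cuts, in retrosynthetic order: the C11–C12 epoxide oxygen; C7–C8 (opens the 14-membered carbocycle); C12–C13 (releases a C8–C12 linker); then C2–C3 and O–C16 together (opens the six-membered lactone).
Enabling feature: in the lactone ring (O, C16, C15, C1, C2, C3), C16–C15–C1–C2 is a 2-methyl dienolate and C3 is an aldehyde carbon. The ring therefore equals a vinylketene silyl acetal plus an α-alkoxy aldehyde, and its C1=C15 alkene can then be reduced under the control of C3/C4.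
Forward order: the lactone ring is made first (step 8) and saturated. The C13 arm is joined to the linker by Negishi coupling, the carbocycle is closed at C7–C8 by a Nozaki–Hiyama–Kishi reaction, and the epoxide comes last.
Stereochemistry: C4 from (S)-linalool; C3 from the BINOL ligand; C1 from hydrogenation anti to the C4 group; C15 by equilibration; the 11E alkene from syn-hydrozirconation; C7 by CBS reduction; C11/C12 from the L-series Shi ketone.

Key step: step 8

Assumption: (S)-(+)-linalool is taken as a commercial compound of high enantiomeric purity, since its carbinol carbon becomes C4 unchanged.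
Assumption: the ketene acetal 14 is drawn as one geometric isomer. Either isomer leads to 16, because C15 and C16 carry no stereochemical information in the product.

Step 1
Reactants: 1 (S)-linalool
Product: 2 (3S)-3-(methoxymethoxy)-3,7-dimethylocta-1,6-diene
Conditions: MOMCl, iPr2NEt, Bu4NI (cat.), CH2Cl2, 0 → 40 °C
Reagents that add atoms: chloromethyl methyl ether, COCCl
Why: MOM protection (O-alkylation by a highly reactive α-chloro ether) works even on tertiary alcohols and leaves the C4 centre untouched.

Step 2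
Reactants: 2 (3S)-3-(methoxymethoxy)-3,7-dimethylocta-1,6-diene
Product: 4 (4S)-4-(methoxymethoxy)-4-methylhex-5-en-1-ol, via (4S)-4-(methoxymethoxy)-4-methylhex-5-enal 3 (not isolated)
Conditions: O3 (1 equiv, Sudan Red 7B end point), CH2Cl2–MeOH, −78 °C; NaBH4, −78 → 0 °C
Reagents that add atoms: ozone, [O-][O+]=O
Why: Chemoselective ozonolysis with reductive work-up should succeed because electrophilic ozone attacks the electron-rich trisubstituted alkene far faster than the vinyl group on the oxygenated quaternary carbon.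

Step 3
Reactants: 4 (4S)-4-(methoxymethoxy)-4-methylhex-5-en-1-ol
Product: 5 triisopropyl{[(4S)-4-(methoxymethoxy)-4-methylhex-5-en-1-yl]oxy}silane
Conditions: TIPSCl, imidazole, DMF, rt
Reagents that add atoms: chlorotriisopropylsilane, CC(C)[Si](Cl)(C(C)C)C(C)C
Why: Standard silylation of a primary alcohol; TIPS is chosen for C7–O so that it outlasts the primary TBS ether placed on C13–O.

Step 4
Reactants: 5 triisopropyl{[(4S)-4-(methoxymethoxy)-4-methylhex-5-en-1-yl]oxy}silane
Product: 7 (2S)-2-(methoxymethoxy)-2-methyl-5-[(triisopropylsilyl)oxy]pentanal, via secondary ozonide 6 (not isolated)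
Conditions: O3, CH2Cl2, −78 °C; PPh3, −78 °C → rt
Reagents that add atoms: ozone, [O-][O+]=O
Why: Ozonolysis of the remaining vinyl group gives the C3 aldehyde, which cannot epimerise because its α-carbon (C4) bears no hydrogen.

Step 5
Reactants: 8 3-bromobut-3-en-1-ol
Product: 9 [(3-bromobut-3-en-1-yl)oxy](tert-butyl)dimethylsilane
Conditions: TBSCl, imidazole, CH2Cl2, rt
Reagents that add atoms: tert-butylchlorodimethylsilane, CC(C)(C)[Si](C)(C)Cl
Why: Standard silylation of a primary alcohol; the four carbons of 8 become C2, C1, C14 and C13.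

Step 6
Reactants: 9 [(3-bromobut-3-en-1-yl)oxy](tert-butyl)dimethylsilane; 10 methyl 2-bromopropanoate (racemic)
Product: 12 methyl 5-[(tert-butyldimethylsilyl)oxy]-2-methyl-3-methylidenepentanoate (racemic), via bromo(1-methoxy-1-oxopropan-2-yl)zinc 11 (not isolated)
Conditions: 10, Zn dust, THF, rt; then 9, Pd(dba)2 (2 mol %), P(t-Bu)3 (4 mol %), THF, rt
Reagents that add atoms: none
Why: Negishi-type coupling of a Reformatsky reagent with an alkenyl bromide (palladium-catalysed α-alkenylation of an ester) forms C1–C15 under nearly neutral conditions, so the 1,1-disubstituted alkene should stay out of conjugation; the racemic α-carbon becomes sp2 in step 7.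

Step 7
Reactants: 12 methyl 5-[(tert-butyldimethylsilyl)oxy]-2-methyl-3-methylidenepentanoate
Product: 14 3-{2-[(tert-butyldimethylsilyl)oxy]ethyl}-1-methoxy-2-methyl-1-[(trimethylsilyl)oxy]buta-1,3-diene, via lithium dienolate 13 (not isolated)
Conditions: LiN(iPr)2, THF, −78 °C; Me3SiCl, −78 → 0 °C; non-aqueous work-up, used at once
Reagents that add atoms: chlorotrimethylsilane, C[Si](C)(C)Cl
Why: Enolisation and O-silylation of an ester; removing the single, doubly activated C15–H of the β,γ-unsaturated ester gives only the C2=C1–C15=C16 dienolate, and the hindered α-carbon favours silylation on oxygen.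

Step 8
Reactants: 7 (2S)-2-(methoxymethoxy)-2-methyl-5-[(triisopropylsilyl)oxy]pentanal; 14 3-{2-[(tert-butyldimethylsilyl)oxy]ethyl}-1-methoxy-2-methyl-1-[(trimethylsilyl)oxy]buta-1,3-diene
Product: 16 (6R)-4-{2-[(tert-butyldimethylsilyl)oxy]ethyl}-6-{(2S)-2-(methoxymethoxy)-5-[(triisopropylsilyl)oxy]pentan-2-yl}-3-methyl-5,6-dihydro-2H-pyran-2-one, via cyclic mixed orthoester 15 (not isolated)
Conditions: Ti(OiPr)4 (20 mol %), (R)-BINOL (22 mol %), 4 Å MS, 14 (2 equiv), CH2Cl2, −20 °C → rt; then CF3CO2H (cat.), CH2Cl2, 0 °C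
Reagents that add atoms: none
Why: The titanium BINOLate binds the aldehyde oxygen of 7, the free diene terminus C2 attacks C3, and the developing alkoxide closes on C16 across the cisoid diene (asynchronous [4+2]) to give orthoester 15, which loses Me3SiOMe to leave the lactone carbonyl; the trace acid also lactonises any open-chain (Z)-δ-silyloxy enoate from a stepwise Mukaiyama path. The closest known reaction type is the chiral-Lewis-acid-catalysed hetero-Diels–Alder or vinylogous Mukaiyama aldol reaction of 1-alkoxy-1-silyloxy dienes with aldehydes to give 5,6-dihydropyran-2-ones. The single ring formed, the six-membered lactone (O, C16, C15, C1, C2, C3), closes by cycloaddition or, in the stepwise variant, by 6-exo-trig attack of the C3 oxygen on C16. C3 is the only new stereocentre and is set by the ligand: by analogy with related titanium–BINOL additions, (R)-BINOL should expose the Re face and give 3R, while the C4 centre, whose methyl and methylene arms differ little, should exert little bias of its own. The step needs γ- rather than α-attack and a cisoid diene; C15 is fully substituted, so α-attack would have to build a quaternary carbon, C2 is the only unsubstituted terminus, and the substituents on C1 and C15 penalise the transoid conformer. The steric demand of both partners is offset by the inductive activation of the aldehyde by its α-acetal oxygen, the excess of diene and the high catalyst loading.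

Step 9
Reactants: 16 (6R)-4-{2-[(tert-butyldimethylsilyl)oxy]ethyl}-6-{(2S)-2-(methoxymethoxy)-5-[(triisopropylsilyl)oxy]pentan-2-yl}-3-methyl-5,6-dihydro-2H-pyran-2-one
Product: 17 (3R,4R,6R)-4-{2-[(tert-butyldimethylsilyl)oxy]ethyl}-6-{(2S)-2-(methoxymethoxy)-5-[(triisopropylsilyl)oxy]pentan-2-yl}-3-methyltetrahydro-2H-pyran-2-one (all-cis)
Conditions: H2 (60 bar), 5% Rh/Al2O3, EtOAc, rt
Reagents that add atoms: none
Why: Heterogeneous catalytic hydrogenation adds both hydrogens syn from the ring face anti to the bulky pseudo-equatorial C4 group, as is known for 3,4,6-trisubstituted 5,6-dihydropyran-2-ones; this should set C1 (R, cis to C3) and place C17 cis for the time being, and the molecule has no allylic C–O bond or arene to lose.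

Step 10
Reactants: 17 all-cis lactone (3R,4R,6R)
Product: 18 (3S,4R,6R)-4-{2-[(tert-butyldimethylsilyl)oxy]ethyl}-6-{(2S)-2-(methoxymethoxy)-5-[(triisopropylsilyl)oxy]pentan-2-yl}-3-methyltetrahydro-2H-pyran-2-one (all-equatorial)
Conditions: DBU, toluene, 60 °C
Reagents that add atoms: none
Why: Base-mediated epimerisation through the lactone enolate (thermodynamic control) should move the C17 methyl from axial to equatorial, trans to the C1 side chain, giving 15S; C1, C3 and C4 carry no acidic hydrogen.

Step 11
Reactants: 18 all-equatorial lactone (3S,4R,6R)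
Product: 19 (3S,4R,6R)-4-(2-hydroxyethyl)-6-{(2S)-2-(methoxymethoxy)-5-[(triisopropylsilyl)oxy]pentan-2-yl}-3-methyltetrahydro-2H-pyran-2-one
Conditions: HF·pyridine, pyridine, THF, 0 °C
Reagents that add atoms: none
Why: Selective desilylation: a primary TBS ether is cleaved well before a primary TIPS ether, and the cold buffered medium should keep the free C13 hydroxyl from translactonising onto C16.

Step 12
Reactants: 19 C13 alcohol
Product: 20 (3S,4S,6R)-4-(2-iodoethyl)-6-{(2S)-2-(methoxymethoxy)-5-[(triisopropylsilyl)oxy]pentan-2-yl}-3-methyltetrahydro-2H-pyran-2-one (same spatial arrangement; the C4 descriptor changes only through priority)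
Conditions: I2, PPh3, imidazole, CH2Cl2, 0 °C
Reagents that add atoms: iodine, II
Why: The Appel-type iodination of a primary alcohol is fast and near neutral, so it removes the translactonisation risk immediately and spares the MOM, TIPS and lactone groups.

Step 13
Reactants: 21 pent-3-yn-1-ol
Product: 23 (3E)-4-iodopent-3-en-1-ol, via alkenylzirconocene 22 (not isolated)
Conditions: Cp2ZrHCl (2.5 equiv), THF, rt → 40 °C; I2, 0 °C
Reagents that add atoms: iodine, II
Why: Hydrozirconation–iodinolysis: syn addition of Zr–H, with zirconium settling on the less hindered methyl-bearing carbon in the presence of excess reagent, followed by iodinolysis with retention, fixes the E geometry of the future C11=C12 alkene.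

Step 14
Reactants: 23 (3E)-4-iodopent-3-en-1-ol
Product: 24 (3E)-4-iodopent-3-en-1-yl 4-methylbenzenesulfonate
Conditions: TsCl, Et3N, DMAP (cat.), CH2Cl2, 0 °C
Reagents that add atoms: 4-methylbenzenesulfonyl chloride, Cc1ccc(cc1)S(=O)(=O)Cl
Why: Sulfonylation of a primary alcohol activates C9 for substitution without affecting the alkenyl iodide.

Step 15
Reactants: 24 (3E)-4-iodopent-3-en-1-yl 4-methylbenzenesulfonate; 25 lithium acetylide–ethane-1,2-diamine complex (LiC≡CH·H2NCH2CH2NH2)
Product: 26 (5E)-6-iodohept-5-en-1-yne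
Conditions: DMSO, 15–25 °C
Reagents that add atoms: none
Why: SN2 alkylation of an acetylide by a primary tosylate in a dipolar aprotic solvent adds C8 and C19; the alkenyl iodide, whose vicinal hydrogen is cis to iodine, should resist elimination.

Step 16
Reactants: 26 (5E)-6-iodohept-5-en-1-yne
Product: 28 (5E)-2-bromo-6-iodohepta-1,5-diene, via (Z)-2-bromoalkenylborane 27 (not isolated)
Conditions: B-Br-9-BBN, CH2Cl2, 0 °C; AcOH, 0 °C → rt
Reagents that add atoms: 9-bromo-9-borabicyclo[3.3.1]nonane, BrB1C2CCCC1CCC2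
Why: Bromoboration–protodeboronation is specific for terminal alkynes and places bromine on the internal carbon (C8), leaving the trisubstituted iodoalkene untouched.

Step 17
Reactants: 20 C13 iodide; 28 (5E)-2-bromo-6-iodohepta-1,5-diene
Product: 30 (3S,4R,6R)-4-[(3E)-7-bromo-3-methylocta-3,7-dien-1-yl]-6-{(2S)-2-(methoxymethoxy)-5-[(triisopropylsilyl)oxy]pentan-2-yl}-3-methyltetrahydro-2H-pyran-2-one, via alkylzinc iodide 29 (not isolated)
Conditions: 20, Zn dust, LiCl, THF, 30 °C; then 28 (1.2 equiv), PdCl2(dppf) (5 mol %), THF, rt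
Reagents that add atoms: none
Why: Negishi sp3–sp2 coupling forms C12–C13: zinc inserts into the primary C–I bond without touching the lactone, and zerovalent palladium adds to the alkenyl C–I bond of 28 much faster than to its C–Br bond and with retention of the E geometry.

Step 18
Reactants: 30 bromodiene TIPS ether
Product: 31 (3S,4R,6R)-4-[(3E)-7-bromo-3-methylocta-3,7-dien-1-yl]-6-[(2S)-5-hydroxy-2-(methoxymethoxy)pentan-2-yl]-3-methyltetrahydro-2H-pyran-2-one
Conditions: Bu4NF, AcOH, THF, rt
Reagents that add atoms: none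
Why: Fluoride desilylation buffered with acetic acid frees C7–OH while the lactone, the C15 centre, the MOM ether and the alkenyl bromide remain intact.

Step 19
Reactants: 31 C7 alcohol
Product: 32 (4S)-4-{(2R,4R,5S)-4-[(3E)-7-bromo-3-methylocta-3,7-dien-1-yl]-5-methyl-6-oxotetrahydro-2H-pyran-2-yl}-4-(methoxymethoxy)pentanal
Conditions: Dess–Martin periodinane, CH2Cl2, rt
Reagents that add atoms: none
Why: Dess–Martin oxidation takes the primary alcohol cleanly to the aldehyde; the MOM group on C4–O prevents five-membered lactol formation with C7.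

Step 20
Reactants: 32 bromo aldehyde
Product: 34 macrocyclic allylic alcohol (14-membered carbocycle C1–C14 bridged by the lactone; 11E; C4 OMOM; C8 methylidene; C7 OH as a mixture of epimers), via alkenylchromium dichloride 33 (not isolated)
Conditions: CrCl2 (10 equiv), NiCl2 (0.2 equiv), DMSO–THF, slow addition to 0.003 M, rt → 40 °C
Reagents that add atoms: none
Why: The Nozaki–Hiyama–Kishi reaction (nickel-catalysed formation of alkenylchromium 33 and its aldehyde-selective addition) under high dilution closes the 14-membered ring at C7–C8 and delivers the methylidene carbinol directly; C7 is not controlled here and both epimers converge in step 21.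

Step 21
Reactants: 34 macrocyclic allylic alcohol (C7 epimers)
Product: 35 macrocyclic α-methylidene ketone (C7 ketone; 11E; C4 OMOM)
Conditions: Dess–Martin periodinane, CH2Cl2, 0 °C → rt
Reagents that add atoms: none
Why: Dess–Martin oxidation of the allylic alcohol merges the two C7 epimers into one enone under mild conditions.

Step 22
Reactants: 35 macrocyclic α-methylidene ketone
Product: 36 (7R)-macrocyclic allylic alcohol (11E; C4 OMOM)
Conditions: (S)-Me-CBS oxazaborolidine (0.5 equiv), catecholborane, toluene, −78 °C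
Reagents that add atoms: none
Why: Corey–Bakshi–Shibata reduction: the branched alkenyl side (C8) acts as the large group and the C6 methylene as the small one, so the (S)-catalyst should give 7R, the same sense as acetophenone to (R)-1-phenylethanol; cold catecholborane spares the alkenes and the lactone.

Step 23
Reactants: 36 (7R)-macrocyclic allylic alcohol
Product: 37 (1R,3R,4S,7R,15S,11E)-diene diol (11,12-deoxy precursor of the target)
Conditions: PPTS, t-BuOH, 80 °C
Reagents that add atoms: none
Why: Mild acid-catalysed transacetalisation removes the MOM group under conditions that allylic alcohols tolerate, and the hindered solvent cannot open the lactone.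

Step 24
Reactants: 37 diene diol
Product: 38 CNP0262409.1 (1R,3R,4S,7R,11S,12S,15S)
Conditions: ent-Shi ketone (1,2:4,5-di-O-isopropylidene-β-L-erythro-2,3-hexodiulo-2,6-pyranose, 0.5 equiv), KHSO5 (as 2KHSO5·KHSO4·K2SO4), K2CO3, Bu4NHSO4, MeCN–CH2(OMe)2–aq. Na2B4O7 buffer, 0 °C
Reagents that add atoms: potassium peroxymonosulfate, [K+].[O-]S(=O)(=O)OO
Why: Shi epoxidation: the chiral dioxirane reacts through a spiro transition state with E-trisubstituted alkenes; the D-fructose-derived ketone gives R,R epoxides for this substitution pattern, so its enantiomer should give 11S,12S, and the 1,1-disubstituted, inductively deactivated C8 methylidene is a poor substrate.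

Compound list
1 | (S)-linalool | C=C[C@@](C)(O)CCC=C(C)C | starting material
2 | (3S)-3-(methoxymethoxy)-3,7-dimethylocta-1,6-diene | C=C[C@@](C)(OCOC)CCC=C(C)C | intermediate
3 | (4S)-4-(methoxymethoxy)-4-methylhex-5-enal (not isolated) | C=C[C@@](C)(OCOC)CCC=O | intermediate
4 | (4S)-4-(methoxymethoxy)-4-methylhex-5-en-1-ol | C=C[C@@](C)(OCOC)CCCO | intermediate
5 | triisopropyl{[(4S)-4-(methoxymethoxy)-4-methylhex-5-en-1-yl]oxy}silane | C=C[C@@](C)(OCOC)CCCO[Si](C(C)C)(C(C)C)C(C)C | intermediate
6 | secondary ozonide (3-substituted 1,2,4-trioxolane) of 5 (not isolated) | C1OC(OO1)[C@@](C)(OCOC)CCCO[Si](C(C)C)(C(C)C)C(C)C | intermediate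
7 | (2S)-2-(methoxymethoxy)-2-methyl-5-[(triisopropylsilyl)oxy]pentanal | O=C[C@@](C)(OCOC)CCCO[Si](C(C)C)(C(C)C)C(C)C | intermediate
8 | 3-bromobut-3-en-1-ol | C=C(Br)CCO | starting material
9 | [(3-bromobut-3-en-1-yl)oxy](tert-butyl)dimethylsilane | C=C(Br)CCO[Si](C)(C)C(C)(C)C | intermediate
10 | methyl 2-bromopropanoate (racemic) | CC(Br)C(=O)OC | starting material
11 | bromo(1-methoxy-1-oxopropan-2-yl)zinc (not isolated) | COC(=O)C(C)[Zn]Br | intermediate
12 | methyl 5-[(tert-butyldimethylsilyl)oxy]-2-methyl-3-methylidenepentanoate (racemic) | C=C(CCO[Si](C)(C)C(C)(C)C)C(C)C(=O)OC | intermediate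
13 | lithium dienolate of 12 (not isolated) | C=C(CCO[Si](C)(C)C(C)(C)C)C(C)=C(OC)O[Li] | intermediate
14 | 3-{2-[(tert-butyldimethylsilyl)oxy]ethyl}-1-methoxy-2-methyl-1-[(trimethylsilyl)oxy]buta-1,3-diene | C=C(CCO[Si](C)(C)C(C)(C)C)/C(C)=C(/OC)O[Si](C)(C)C | intermediate
15 | cyclic mixed orthoester (2-methoxy-2-silyloxy-5,6-dihydro-2H-pyran cycloadduct; C16 undefined; not isolated) | CC1=C(CCO[Si](C)(C)C(C)(C)C)C[C@@H](OC1(OC)O[Si](C)(C)C)[C@@](C)(OCOC)CCCO[Si](C(C)C)(C(C)C)C(C)C | intermediate
16 | (6R)-4-{2-[(tert-butyldimethylsilyl)oxy]ethyl}-6-{(2S)-2-(methoxymethoxy)-5-[(triisopropylsilyl)oxy]pentan-2-yl}-3-methyl-5,6-dihydro-2H-pyran-2-one | CC1=C(CCO[Si](C)(C)C(C)(C)C)C[C@@H](OC1=O)[C@@](C)(OCOC)CCCO[Si](C(C)C)(C(C)C)C(C)C | intermediate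
17 | (3R,4R,6R) all-cis saturated lactone | CC(C)(C)[Si](C)(C)OCC[C@@H]1C[C@@H](OC(=O)[C@@H]1C)[C@@](C)(OCOC)CCCO[Si](C(C)C)(C(C)C)C(C)C | intermediate
18 | (3S,4R,6R) all-equatorial saturated lactone | CC(C)(C)[Si](C)(C)OCC[C@@H]1C[C@@H](OC(=O)[C@H]1C)[C@@](C)(OCOC)CCCO[Si](C(C)C)(C(C)C)C(C)C | intermediate
19 | C13 alcohol (3S,4R,6R) | OCC[C@@H]1C[C@@H](OC(=O)[C@H]1C)[C@@](C)(OCOC)CCCO[Si](C(C)C)(C(C)C)C(C)C | intermediate
20 | C13 iodide (3S,4S,6R) | ICC[C@@H]1C[C@@H](OC(=O)[C@H]1C)[C@@](C)(OCOC)CCCO[Si](C(C)C)(C(C)C)C(C)C | intermediate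
21 | pent-3-yn-1-ol | CC#CCCO | starting material
22 | (E)-alkenylzirconocene chloride, O-zirconated (not isolated) | C/C(=C\CCO[Zr](Cl)(C1C=CC=C1)C1C=CC=C1)[Zr](Cl)(C1C=CC=C1)C1C=CC=C1 | intermediate
23 | (3E)-4-iodopent-3-en-1-ol | C/C(I)=C\CCO | intermediate
24 | (3E)-4-iodopent-3-en-1-yl 4-methylbenzenesulfonate | C/C(I)=C\CCOS(=O)(=O)c1ccc(C)cc1 | intermediate
25 | lithium acetylide–ethane-1,2-diamine complex | [Li]C#C.NCCN | starting material
26 | (5E)-6-iodohept-5-en-1-yne | C#CCC/C=C(\C)I | intermediate
27 | (Z)-2-bromoalkenyl-9-borabicyclo[3.3.1]nonane (not isolated) | Br/C(CC/C=C(\C)I)=C\B1C2CCCC1CCC2 | intermediate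
28 | (5E)-2-bromo-6-iodohepta-1,5-diene | C=C(Br)CC/C=C(\C)I | intermediate
29 | alkylzinc iodide from 20 (not isolated) | I[Zn]CC[C@@H]1C[C@@H](OC(=O)[C@H]1C)[C@@](C)(OCOC)CCCO[Si](C(C)C)(C(C)C)C(C)C | intermediate
30 | Negishi product, bromodiene TIPS ether | C=C(Br)CC/C=C(\C)CC[C@@H]1C[C@@H](OC(=O)[C@H]1C)[C@@](C)(OCOC)CCCO[Si](C(C)C)(C(C)C)C(C)C | intermediate
31 | C7 alcohol | C=C(Br)CC/C=C(\C)CC[C@@H]1C[C@@H](OC(=O)[C@H]1C)[C@@](C)(OCOC)CCCO | intermediate
32 | C7 aldehyde | C=C(Br)CC/C=C(\C)CC[C@@H]1C[C@@H](OC(=O)[C@H]1C)[C@@](C)(OCOC)CCC=O | intermediate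
33 | alkenylchromium dichloride (not isolated) | C=C([Cr](Cl)Cl)CC/C=C(\C)CC[C@@H]1C[C@@H](OC(=O)[C@H]1C)[C@@](C)(OCOC)CCC=O | intermediate
34 | macrocyclic allylic alcohol, C7 epimers | C=C1CC/C=C(\C)CC[C@@H]2C[C@@H](OC(=O)[C@H]2C)[C@@](C)(OCOC)CCC1O | intermediate
35 | macrocyclic α-methylidene ketone | C=C1CC/C=C(\C)CC[C@@H]2C[C@@H](OC(=O)[C@H]2C)[C@@](C)(OCOC)CCC1=O | intermediate
36 | (7R)-macrocyclic allylic alcohol, C4 OMOM | C=C1CC/C=C(\C)CC[C@@H]2C[C@@H](OC(=O)[C@H]2C)[C@@](C)(OCOC)CC[C@H]1O | intermediate
37 | diene diol | C=C1CC/C=C(\C)CC[C@@H]2C[C@@H](OC(=O)[C@H]2C)[C@@](C)(O)CC[C@H]1O | intermediate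
38 | CNP0262409.1 | C=C1CC[C@@H]2O[C@@]2(C)CC[C@@H]2C[C@@H](OC(=O)[C@H]2C)[C@@](C)(O)CC[C@H]1O | target

Total step count: 24.
Longest linear sequence: 17 steps from (S)-linalool (steps 1–4, 8–12, 17–24).

Steps most likely to fail

Step 8. The two hindered partners may combine so slowly that the ketene acetal is lost to hydrolysis or silyl transfer. The ligand may also discriminate poorly between the aldehyde faces. Finally, addition through a transoid diene may give an (E)-enoate that cannot lactonise.
The fallback forms the same C2–C3 and O–C16 bonds in separate operations and closes the ring at C1=C15. It sets out from aldehyde 7 and returns at 16.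
- Commercial 4-hydroxybutan-2-one is silylated (TBSCl, imidazole) to 4-[(tert-butyldimethylsilyl)oxy]butan-2-one F1.
- F1 is enolised on its methyl side with the enantiomer of Ipc2BCl that attacks the Re face (Et3N, Et2O) and added to 7 at −78 °C. This gives the (3R)-β-hydroxy ketone F2.
- The C3 hydroxyl of F2 is acylated with 2-(diethoxyphosphoryl)propanoic acid (DCC, DMAP) to give the phosphonopropanoate F3.
- An intramolecular Horner–Wadsworth–Emmons olefination (LiCl, DBU, MeCN) then gives 16.

Step 9. The tetrasubstituted conjugated alkene may resist saturation, or it may isomerise on the catalyst surface and be reduced with poor facial selectivity.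
The fallback lowers the substitution of the alkene by leaving C17 out until after the reduction. It sets out from 9 and 7 and returns at 18, replacing steps 6–10.
- 9 is coupled as in step 6 with bromo(2-methoxy-2-oxoethyl)zinc F4 (from methyl bromoacetate and Zn) to give methyl 5-[(tert-butyldimethylsilyl)oxy]-3-methylidenepentanoate F5.
- LiN(iPr)2 and Me3SiCl convert F5 into the C15-unsubstituted silyl ketene acetal diene F6.
- The titanium–BINOL annulation of step 8 with 7 gives the trisubstituted dihydropyranone F7.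
- H2 (1 bar) over Pd/C in EtOAc should give the cis-4,6-disubstituted lactone F8.
- Enolate methylation (LiN(iPr)2, MeI, THF, −78 °C) anti to the C1 side chain installs C17 trans and gives 18.

Step 20. Activation of the alkenyl bromide by nickel may be slow. Oligomerisation, aldehyde reduction or pinacol coupling could then outrun ring closure.
The fallback closes the same C7–C8 bond by nickel-catalysed reductive alkyne–aldehyde coupling. It sets out from 20 (through its zinc reagent 29) and alkyne 26, and returns at 34.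
- 29 and 26 are coupled under PdCl2(dppf) to give the enyne TIPS ether F9; the weakly basic alkylzinc iodide should tolerate the terminal alkyne.
- Bu4NF/AcOH gives the enyne alcohol F10, and Dess–Martin oxidation gives the ynal F11.
- Ni(cod)2 with the bulky carbene 1,3-bis(2,6-diisopropylphenyl)imidazol-2-ylidene and Et3SiH, in THF at high dilution, should join C7 to the internal alkyne carbon C8. This gives the macrocyclic C7 triethylsilyl ether F12 with the exocyclic methylidene.
- HF·pyridine then gives 34.

Further compounds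
F1 | step 8 | 4-[(tert-butyldimethylsilyl)oxy]butan-2-one | CC(=O)CCO[Si](C)(C)C(C)(C)C
F2 | step 8 | (3R)-β-hydroxy ketone (C1 ketone, C3 OH, C4 OMOM) | CC(C)(C)[Si](C)(C)OCCC(=O)C[C@@H](O)[C@@](C)(OCOC)CCCO[Si](C(C)C)(C(C)C)C(C)C
F3 | step 8 | 2-(diethoxyphosphoryl)propanoate of F2 | CC(C)(C)[Si](C)(C)OCCC(=O)C[C@@H](OC(=O)C(C)P(=O)(OCC)OCC)[C@@](C)(OCOC)CCCO[Si](C(C)C)(C(C)C)C(C)C
F4 | step 9 | bromo(2-methoxy-2-oxoethyl)zinc | COC(=O)C[Zn]Br
F5 | step 9 | methyl 5-[(tert-butyldimethylsilyl)oxy]-3-methylidenepentanoate | C=C(CCO[Si](C)(C)C(C)(C)C)CC(=O)OC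
F6 | step 9 | 3-{2-[(tert-butyldimethylsilyl)oxy]ethyl}-1-methoxy-1-[(trimethylsilyl)oxy]buta-1,3-diene | C=C(CCO[Si](C)(C)C(C)(C)C)C=C(OC)O[Si](C)(C)C
F7 | step 9 | (6R)-4,6-disubstituted 5,6-dihydro-2H-pyran-2-one lacking C17 | C1=C(CCO[Si](C)(C)C(C)(C)C)C[C@@H](OC1=O)[C@@](C)(OCOC)CCCO[Si](C(C)C)(C(C)C)C(C)C
F8 | step 9 | cis-4,6-disubstituted tetrahydro-2H-pyran-2-one lacking C17 | CC(C)(C)[Si](C)(C)OCC[C@@H]1C[C@@H](OC(=O)C1)[C@@](C)(OCOC)CCCO[Si](C(C)C)(C(C)C)C(C)C
F9 | step 20 | enyne TIPS ether | C#CCC/C=C(\C)CC[C@@H]1C[C@@H](OC(=O)[C@H]1C)[C@@](C)(OCOC)CCCO[Si](C(C)C)(C(C)C)C(C)C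
F10 | step 20 | enyne alcohol | C#CCC/C=C(\C)CC[C@@H]1C[C@@H](OC(=O)[C@H]1C)[C@@](C)(OCOC)CCCO
F11 | step 20 | ynal | C#CCC/C=C(\C)CC[C@@H]1C[C@@H](OC(=O)[C@H]1C)[C@@](C)(OCOC)CCC=O
F12 | step 20 | macrocyclic C7 triethylsilyl ether (C7 epimers) | C=C1CC/C=C(\C)CC[C@@H]2C[C@@H](OC(=O)[C@H]2C)[C@@](C)(OCOC)CCC1O[Si](CC)(CC)CC
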